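**Retrosynthetic overview**
- Vismiaphenone F ⇒ open-chain 3,5-diprenyl benzophenone: break the pyran O–CMe2 bond. Forward, DDQ dehydrogenates the C5 prenyl group to an ortho-quinone methide that closes by oxa-6π electrocyclisation on the 4-OH, as in the biosynthetic prenyl → chromene oxidation. It is run last, unprotected, and must choose between two prenyl groups.
- Diprenyl benzophenone ⇒ 2,4,4'-trihydroxy-6-methoxybenzophenone + 2 prenyl bromide: two aryl–CH2 bonds, by prenyltransferase-like double C-prenylation.
- Trihydroxy-methoxybenzophenone ⇒ 5-methoxyresorcinol + 4-hydroxybenzoic acid: aryl–C(=O) bond by Friedel–Crafts acylation; the O-methyl group is bought.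
- Ring order: both benzene rings are bought; the 2H-pyran ring is the only ring made and is closed in the final step. No protecting groups.

Assumption: the target has no stereocentre and no stereogenic double bond, so it is achiral and no enantiocontrol is needed.
Numbering used below for the benzophenones: C1 carries the aroyl group, then C2 (OH), C3, C4 (OH), C5, C6 (OMe); the B-ring OH is 4'.

**Step 1**
Reactants: 1 5-methoxyresorcinol (5-methoxybenzene-1,3-diol); 2 4-hydroxybenzoic acid
Product: 3 (2,4-dihydroxy-6-methoxyphenyl)(4-hydroxyphenyl)methanone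
Conditions: Eaton's reagent (P2O5/MeSO3H 1:10 w/w), 60–70 °C, 2 h; ice-water; chromatography
Reagents that add atoms: none
Why: Friedel–Crafts acylation of the very electron-rich ring by the acylium ion of 2; attack at C4/C6 of 1 (para to one OH, two equivalent sites) is expected to beat C2, as in the Vilsmeier formylation of 1, giving the 2,4-dihydroxy-6-methoxy pattern, and the minor 2,6-dihydroxy-4-methoxy isomer is separated; no stereocentre is formed.

**Step 2**
Reactants: 3 (2,4-dihydroxy-6-methoxyphenyl)(4-hydroxyphenyl)methanone; 4 prenyl bromide (1-bromo-3-methylbut-2-ene; 2.2 equiv, two are incorporated)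
Product: 5 [2,4-dihydroxy-6-methoxy-3,5-bis(3-methylbut-2-en-1-yl)phenyl](4-hydroxyphenyl)methanone
Conditions: 10% aq KOH, 0 °C → rt, 3 h; then 1 M HCl
Reagents that add atoms: none
Why: Nuclear C-prenylation of an ambident phloroglucinol-type phenoxide, which reacts at carbon in water because the oxygens are hydrogen-bonded; C3 and C5 are the only free A-ring carbons, while the 4'-phenoxide is a weakly nucleophilic vinylogous carboxylate on a deactivated ring; no stereocentre is formed.

**Step 3**
Reactants: 5 [2,4-dihydroxy-6-methoxy-3,5-bis(3-methylbut-2-en-1-yl)phenyl](4-hydroxyphenyl)methanone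
Product: 7 vismiaphenone F, via ortho-quinone methide 6 (not isolated)
Conditions: DDQ (1.05 equiv), dry 1,4-dioxane, rt, 1–3 h
Reagents that add atoms: none
Why: DDQ dehydrogenative chromene formation from an ortho-prenylphenol (benzylic hydride abstraction, loss of the phenol proton to the ortho-quinone methide, oxa-6π electrocyclisation); the C5 CH2 is predicted to react first because its para oxygen is the in-plane, hydrogen-bond-polarised 2-OH whereas the C3 CH2 is para to the twisted 6-OMe, and quinone methide 6 can only close on O4 because O6 is methylated and the chelated 2-OH is a poor partner; no stereocentre is formed.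

**Compound list**
1 | 5-methoxyresorcinol (5-methoxybenzene-1,3-diol) | COc1cc(O)cc(O)c1 | starting material
2 | 4-hydroxybenzoic acid | OC(=O)c1ccc(O)cc1 | starting material
3 | (2,4-dihydroxy-6-methoxyphenyl)(4-hydroxyphenyl)methanone | COc1cc(O)cc(O)c1C(=O)c1ccc(O)cc1 | intermediate
4 | prenyl bromide (1-bromo-3-methylbut-2-ene) | CC(C)=CCBr | starting material
5 | [2,4-dihydroxy-6-methoxy-3,5-bis(3-methylbut-2-en-1-yl)phenyl](4-hydroxyphenyl)methanone (open-chain diprenyl precursor) | COc1c(CC=C(C)C)c(O)c(CC=C(C)C)c(O)c1C(=O)c1ccc(O)cc1 | intermediate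
6 | (6Z)-3-hydroxy-4-(4-hydroxybenzoyl)-5-methoxy-6-(3-methylbut-2-en-1-ylidene)-2-(3-methylbut-2-en-1-yl)cyclohexa-2,4-dien-1-one (ortho-quinone methide) | CC(C)=C/C=C1\C(=O)C(CC=C(C)C)=C(O)C(C(=O)c2ccc(O)cc2)=C1OC | intermediate
7 | vismiaphenone F, [7-hydroxy-5-methoxy-2,2-dimethyl-8-(3-methylbut-2-en-1-yl)-2H-chromen-6-yl](4-hydroxyphenyl)methanone | COc1c2c(c(CC=C(C)C)c(O)c1C(=O)c1ccc(O)cc1)OC(C)(C)C=C2 | target

**Totals**
Total step count: 3. Longest linear sequence: 3 (steps 1 → 2 → 3).

**Steps most likely to fail, with fallbacks**

Step 3 (highest risk: which prenyl group is oxidised; over-oxidation to a bis-chromene). The predicted preference for the C5 prenyl is an electronic argument, not a demonstrated result, and a mixture with the isomer closed from the C3 prenyl is possible. The fallback sets out from 3 and comes back at 7. Compound 3 is treated with 1.0 equiv of 4 in 10% aq KOH at 0 °C. C3, between two phenoxide oxygens, is alkylated first and gives [2,4-dihydroxy-6-methoxy-3-(3-methylbut-2-en-1-yl)phenyl](4-hydroxyphenyl)methanone F1, which is also the mono-alkylated by-product of step 2. F1 is then condensed with 3-methylbut-2-enal (CC(C)=CC=O; ethylenediammonium diacetate cat., PhMe, reflux). Condensation occurs at C5, the only free nucleophilic ring carbon, and the resulting quinone methide closes on the 4-OH, so 7 forms without a regiochemical choice.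

Step 2 (O-prenylation of the 4'-OH, geminal dialkylation at C3, incomplete second alkylation at C5). The fallback sets out from 3 and comes back at 5. It replaces phenoxide alkylation by acid-mediated Friedel–Crafts prenylation of the neutral phenol with 2-methylbut-3-en-2-ol (CC(C)(O)C=C; 3 equiv, BF3·OEt2, 1,4-dioxane, rt). The dimethylallyl cation attacks only the activated A ring, and neither O-alkylation nor dearomatising dialkylation is expected; chroman by-products are the cost. No compound outside the list is made (F0).

Step 1 (regiochemistry of acylation of 1; the 2,6-dihydroxy-4-methoxy isomer could dominate). The fallback sets out from 2 and comes back at 3, using symmetry to remove the choice.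
- Phloroglucinol (Oc1cc(O)cc(O)c1) and 2 in Eaton's reagent at 70 °C give (4-hydroxyphenyl)(2,4,6-trihydroxyphenyl)methanone F2 as a single isomer.
- MOMCl (3.3 equiv), iPr2NEt, CH2Cl2, 0 °C protects all but one chelated OH to give [2-hydroxy-4,6-bis(methoxymethoxy)phenyl][4-(methoxymethoxy)phenyl]methanone F3.
- MeI, K2CO3, acetone, reflux methylates the remaining OH to give [2-methoxy-4,6-bis(methoxymethoxy)phenyl][4-(methoxymethoxy)phenyl]methanone F4.
- HCl, MeOH, 50 °C removes the three MOM groups and delivers 3.

**Further compounds**
F1 | step 3 | [2,4-dihydroxy-6-methoxy-3-(3-methylbut-2-en-1-yl)phenyl](4-hydroxyphenyl)methanone | COc1cc(O)c(CC=C(C)C)c(O)c1C(=O)c1ccc(O)cc1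
F0 | step 2 | none | none
F2 | step 1 | (4-hydroxyphenyl)(2,4,6-trihydroxyphenyl)methanone | Oc1ccc(cc1)C(=O)c1c(O)cc(O)cc1O
F3 | step 1 | [2-hydroxy-4,6-bis(methoxymethoxy)phenyl][4-(methoxymethoxy)phenyl]methanone | COCOc1ccc(cc1)C(=O)c1c(O)cc(OCOC)cc1OCOC
F4 | step 1 | [2-methoxy-4,6-bis(methoxymethoxy)phenyl][4-(methoxymethoxy)phenyl]methanone | COCOc1ccc(cc1)C(=O)c1c(OC)cc(OCOC)cc1OCOC
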